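## The problem

CNP0232921.1 (43) consists of two bicyclic halves that meet only through the C9 methylene and the E-configured trisubstituted exocyclic alkene C7=C8. The western half is a trans-fused oxepan-3-one/cyclohexane (O20, C17, C15, C14, C13, C11, C21 and C10, C11, C21–C24); the eastern half is a cis-fused decalin (ring C: C2–C7; ring D: C5, C6, C27, C30–C32). Eight stereocentres have to be set, four per half (C10, C11, C21, C24 and C2, C5, C6, C32). No centre of one half can steer a centre of the other across the CH2–CH= link, so each half needs its own source of absolute configuration and the halves should be joined late.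

In the west, C21 can control the quaternary C11 (anti conjugate addition to a 4-silyloxy enone), and the axial C11 methyl then shields one face at C10 and C24. The C24 carbinol carries its methyl axial and syn to the C11 methyl, which is the epimer that direct methyl addition to a C24 ketone would not give. In the east, the cis fusion (C5/C6) must come from a suprafacial ring-forming step, and the C32 methyl again sits on the hindered, concave face. C2 and C6 flank C7 and are epimerisable whenever C7 is a carbonyl, and epimerisation at C6 would lead to the trans-decalin.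

The sensitive groups are two tertiary alcohols (dehydration), an α-alkoxy ketone with enolisable C14, and an exocyclic alkene on a doubly α-branched carbon whose geometry rests only on the steric difference between C2 and C6.

The feature that opens the key step: in the oxepanone the carbonyl carbon C15 lies between C14 and the fully substituted, oxygen-bearing C17. The array O20–C17–C15(=O)–C14 is what a six-membered cyclic enol ether C14=C17 becomes when one carbene carbon is inserted between its alkene carbons, so the seven-membered ether never has to be closed by etherification.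

## Retrosynthesis

**Unmasking.** Target 43 is taken back to its bis(triethylsilyl) ether 42. No skeletal bond is cut; the two tertiary alcohols are simply kept silent through the organometallic steps.

**C8–C9.** Compound 42 is cut between C8 and C9 into the western acid 27 (C9 as the CH2 of a CH2CO2H group, the carboxyl carbon to be lost) and the eastern (E)-alkenyl bromide 38. The neighbouring cut, C7=C8 by olefination of ketone 37 with a western ylide, would ask a large basic reagent to add to a ketone flanked by two branched, epimerisable α-carbons. The cut at C9–C10 would tie the eastern half to the west before the ring expansion. Cutting C8–C9 lets the alkene geometry be settled on a small fragment and carried over with retention. The forward step (decarboxylative alkenylation of a redox-active ester with an alkenylzinc) must tolerate a ketone and two silyl ethers and keep the E geometry.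

**C7=C8.** Bromide 38 comes from ketone 37 by bromomethylenation. The one-carbon ylide is the smallest possible partner for the hindered carbonyl, and bromine should settle away from C6, which carries the quaternary C27.

**C32 and C2.** Ketone 37 (silyl ether of 36) is traced to epoxy enone 34, then to methylene enone 33 and ene-dione 32. The C32 carbinol is made by methylenation, epoxidation from the open face and hydride opening, because a methyl nucleophile would enter from that same open face and give the wrong epimer. C2 is set when the enolate of the conjugate reduction is protonated.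

**Ring C.** Ene-dione 32 comes from octalone 30 by allylic oxidation at C7. Octalone 30 is cut at C4–C5 and C6–C7 into 4,4-dimethylcyclohex-2-en-1-one 28 and isoprene 29. This Diels–Alder reaction gives the cis fusion and the whole carbon skeleton of the eastern half in one step from two commodity chemicals. It asks for catalyst control of the absolute configuration and, afterwards, for regioselective oxidation of ring C.

**Oxepanone.** Acid 27 comes from allyl ketone 25 by oxidative cleavage. Ketone 25 comes from alkenyl bromide 22 (bromine marks the future carbonyl carbon C15), 22 from the bromo ketal 21 by replacing methoxy with methyl, and 21 from the six-membered enol ether 18 and bromoform 19 by cutting C14–C15 and C15–C17. Direct seven-membered etherification is slow and a 7-endo epoxide opening is a selectivity gamble, whereas the six-membered ketal forms without ambiguity and the inserted carbon arrives already functionalised. The forward step must discriminate the enol ether from the terminal alkene and must open only the internal cyclopropane bond.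

**C24.** Enol ether 18 goes back through alcohol 17 to the methyl ketal 16, epoxide 15, methylene compound 14 and ketone 13. The ketal masks the enol ether while C24 is oxidised, and the rigid trans-fused bicycle with its axial C11 methyl directs the epoxidation.

**C10 and C11.** Ketal 13 derives from the monocyclic ketone 11, and 11 from the α-methylene ketone 10 by conjugate addition of a vinyl group and kinetic protonation at C10. Direct allylation of the enolate is rejected because the electrophile would take the same open face as the proton and give the C10 epimer. Ketone 10 comes from silyl enol ether 7, which is cut at C11–C13 into enone 4 and the Grignard reagent 6 of bromide 5. The precursor is a simple cyclohexenone with one stereocentre, and the addition must occur anti to the silyloxy group.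

**Enone.** Enone 4 is obtained from 2-methylcyclohex-2-en-1-one 1 through alcohol 2 and silyl ether 3, by enantioselective reduction and allylic oxidation.

## Roads not taken

**Alternative 1:** the decalin would be cut at C3–C4 and C5–C6, and the acyclic trienone A1 would close both rings in an intramolecular Diels–Alder reaction (Me2AlCl or a chiral oxazaborolidinium acid) to the cis-fused octalone A2, with a C32 ketone and a C2=C7 alkene.
- Merits: both rings and the cis fusion form at once, the tether fixes the regiochemistry, and the C2=C7 alkene lets hydroboration put oxygen on C7 without ambiguity.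
- Where it is better: the chosen plan reaches the same oxidation pattern by an allylic oxidation of 30 whose regiochemistry is less certain.
- Weak points: A1 needs a linear sequence of its own, asymmetric induction on a trienone is no better established than on the bimolecular reaction, and C32 still needs the methylene/epoxide detour in the presence of a trisubstituted alkene. The strategy also says nothing about the harder western half or the junction.
- What the chosen plan sets against it: a one-step entry to 30 from two commercial compounds, and a key step that is spent on the oxepanone, the part of the molecule with the fewest reliable solutions.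

**Alternative 2:** ring C would be cut at C6–C7. A palladium hydride (Pd2(dba)3, acetic acid, tri-o-tolylphosphine) would add across the C7≡C8 alkyne of enyne A3, and the alkenylpalladium would insert the C6=C27 alkene to give A4, with ring C closed and an isopropenyl group on C6.
- Merits: the alkene geometry follows from syn addition and is mechanistically fixed.
- Where it is better: the chosen plan relies on a steric preference in the bromomethylenation of 37 for the same geometry.
- Weak points: the complete western bicycle must be carried through the cyclisation. The new C6 centre is set relative to C2 and C5 only through the conformation of the forming ring. Ring D remains to be built from an isopropenyl group and a Weinreb amide, which includes making the quaternary C27 late. The route is linear throughout.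
- What the chosen plan sets against it: convergence, with two fragments of similar size joined two steps from the end, and a decalin whose ring fusion is fixed by a cycloaddition.

**Alternative 3:** the cut is C11–C13 and C9–C10. CuBr·SMe2 and TMSCl would mediate addition of the homoprenyl Grignard reagent A5 to enone 4 anti to the silyloxy group, and the enolate would be allylated at C10 to give A6.
- Merits: the chosen route uses the same enone and the same anti addition, so this road is equally good for C11. Its side chain already holds C14–C17 with the gem-dimethyl group, so epoxidation and acid-mediated attack of O20 on C17 could reach the oxepane in fewer steps than ketalisation, elimination, carbene insertion and methylation.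
- Where it is better: the step count for the oxepane.
- Weak points: the ring closure has to beat 6-exo opening of the same epoxide and is a known source of mixtures. The key step itself closes no ring. Allylation of the enolate should occur on the face away from the pseudo-axial C11 methyl, which is the face that gives the wrong C10 epimer.
- What the chosen plan sets against it: a ring size that cannot go astray (a six-membered ketal enlarged by exactly one carbon), a C15 carbonyl position fixed by the carbene carbon, and C10 set by protonation, not alkylation.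

Key step: step 13

Assumption: the (S)-configured oxazaborolidinium catalyst of step 17 is taken to expose the enone face that leads to (4aR,8aS)-30; if the sense of induction is the reverse, the mirror-image catalyst is used.

## Steps

Step 1
Reactants: 1 2-methylcyclohex-2-en-1-one
Product: 2 (S)-2-methylcyclohex-2-en-1-ol
Conditions: (R)-Me-CBS oxazaborolidine (10 mol%), BH3·SMe2, THF, −20 °C
Reagents that add atoms: none
Why: Corey–Bakshi–Shibata reduction; the α-methyl alkenyl arm acts as the large group, so the (R)-catalyst should give the (S)-alcohol, and this centre (C21) is the source of all western stereochemistry.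

Step 2
Reactants: 2 (S)-2-methylcyclohex-2-en-1-ol
Product: 3 (S)-tert-butyldimethyl[(2-methylcyclohex-2-en-1-yl)oxy]silane
Conditions: TBSCl, imidazole, DMF, 23 °C
Reagents that add atoms: tert-butyldimethylsilyl chloride, CC(C)(C)[Si](C)(C)Cl
Why: Standard silylation; the bulky ether survives the oxidation and later directs the cuprate.

Step 3
Reactants: 3 (S)-tert-butyldimethyl[(2-methylcyclohex-2-en-1-yl)oxy]silane
Product: 4 (S)-4-(tert-butyldimethylsilyloxy)-3-methylcyclohex-2-en-1-one
Conditions: Rh2(cap)4 (cap = caprolactamate, 1 mol%), t-BuOOH, K2CO3, CH2Cl2, 23 °C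
Reagents that add atoms: tert-butyl hydroperoxide, CC(C)(C)OO
Why: Catalytic allylic C–H oxidation of a 1-methylcyclohexene-type alkene occurs at the ring methylene next to the unsubstituted alkene carbon and gives the β-methyl enone; the carbinol centre is not involved.

Step 4
Reactants: 4 (S)-4-(tert-butyldimethylsilyloxy)-3-methylcyclohex-2-en-1-one; 5 2-(2-bromoethyl)-2-methyl-1,3-dioxolane
Product: 7 (3S,4S)-4-(tert-butyldimethylsilyloxy)-3-methyl-3-[2-(2-methyl-1,3-dioxolan-2-yl)ethyl]-1-(trimethylsilyloxy)cyclohex-1-ene, via Grignard reagent 6 (not isolated)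
Conditions: 5, Mg, THF, 25 °C; then 4, CuBr·SMe2 (10 mol%), TMSCl, THF, −78 → −30 °C; Et3N
Reagents that add atoms: chlorotrimethylsilane, C[Si](C)(C)Cl
Why: Copper-catalysed, TMSCl-accelerated conjugate addition; the reagent attacks C11 anti to the C21 silyloxy group, setting the quaternary centre with C13 trans to O20, and the enolate is stored regiodefined as its silyl enol ether.

Step 5
Reactants: 7 silyl enol ether of step 4
Product: 10 (3S,4S)-4-(tert-butyldimethylsilyloxy)-3-methyl-2-methylene-3-[2-(2-methyl-1,3-dioxolan-2-yl)ethyl]cyclohexan-1-one, via Mannich base 8 (not isolated), via methiodide 9 (not isolated)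
Conditions: CH2=NMe2+ I− (Eschenmoser's salt), CH2Cl2, 23 °C; MeI; aq. NaHCO3
Reagents that add atoms: N,N-dimethylmethyleneiminium iodide, C=[N+](C)C.[I-]
Why: Mannich reaction of the silyl enol ether can occur only at C10; quaternisation and Hofmann-type elimination give the α-methylene ketone and so introduce C9.

Step 6
Reactants: 10 α-methylene ketone of step 5
Product: 11 (2S,3S,4S)-2-allyl-4-(tert-butyldimethylsilyloxy)-3-methyl-3-[2-(2-methyl-1,3-dioxolan-2-yl)ethyl]cyclohexan-1-one (allyl cis to the C11 methyl)
Conditions: CH2=CHMgBr, CuBr·SMe2 (10 mol%), THF, −78 °C; aq. NH4Cl at −78 °C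
Reagents that add atoms: vinylmagnesium bromide, C=C[Mg]Br
Why: Copper-catalysed 1,4-addition to the unhindered exocyclic methylene; C10 is set by kinetic protonation of the enolate on the face away from the pseudo-axial C11 methyl, which puts the allyl group equatorial and cis to that methyl (also the more stable epimer).

Step 7
Reactants: 11 allyl ketone of step 6
Product: 13 5-allyl-2-methoxy-2,4a-dimethyloctahydro-6H-chromen-6-one (trans-fused; allyl cis to the 4a-methyl; both anomers), via lactol 12 (not isolated)
Conditions: 1 M HCl, THF, 23 °C; then PPTS, MeOH, 23 °C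
Reagents that add atoms: methanol, CO
Why: Acid removes silyl ether and dioxolane, the freed C21 hydroxyl closes the six-membered lactol on the C17 ketone, and the anomeric hydroxyl is exchanged for methoxy under conditions too mild to ketalise the C24 ketone. The trans fusion follows from step 4, and the ketal masks the future enol ether during step 9.

Step 8
Reactants: 13 ketal ketone of step 7
Product: 14 5-allyl-2-methoxy-2,4a-dimethyl-6-methyleneoctahydro-2H-chromene (trans-fused)
Conditions: Ph3PCH3Br, KOtBu, THF, 0 → 23 °C
Reagents that add atoms: methyltriphenylphosphonium bromide, C[P+](c1ccccc1)(c1ccccc1)c1ccccc1.[Br-]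
Why: Wittig methylenation of an α-branched cyclohexanone; the C10 epimer present is also the thermodynamic one, so the basic ylide cannot erode it.

Step 9
Reactants: 14 methylene compound of step 8
Product: 15 spiro-epoxide of 14 at C24 (epoxide oxygen equatorial and trans to the C11 methyl; CH2 axial)
Conditions: mCPBA (1.05 equiv), NaHCO3, CH2Cl2, −10 °C
Reagents that add atoms: 3-chloroperoxybenzoic acid, OOC(=O)c1cccc(Cl)c1
Why: Prilezhaev epoxidation is faster at the 1,1-disubstituted alkene than at the monosubstituted allyl group; the axial C11 methyl blocks the axial face, so oxygen arrives equatorially and fixes C24.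

Step 10
Reactants: 15 spiro-epoxide of step 9
Product: 16 5-allyl-2-methoxy-2,4a,6-trimethyloctahydro-2H-chromen-6-ol (6-OH equatorial; 6-methyl axial and cis to the 4a-methyl)
Conditions: LiAlH4, THF, 0 °C
Reagents that add atoms: none
Why: Hydride opens the epoxide at its primary carbon (SN2), turning the axial CH2 into the axial methyl and leaving the equatorial tertiary alcohol of the target; ketal and alkene are inert.

Step 11
Reactants: 16 ketal alcohol of step 10
Product: 17 5-allyl-2,4a,6-trimethyl-4a,5,6,7,8,8a-hexahydro-4H-chromen-6-ol (trans-fused enol ether C14=C17)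
Conditions: PPTS, pyridine, PhCl, 135 °C
Reagents that add atoms: none
Why: Acid-catalysed loss of methanol from a cyclic methyl ketal, a standard route to cyclic enol ethers; under these equilibrating conditions the endocyclic trisubstituted enol ether is the thermodynamic product.

Step 12
Reactants: 17 enol ether alcohol of step 11
Product: 18 triethylsilyl ether of 17
Conditions: TESOTf, 2,6-lutidine, CH2Cl2, −78 → 0 °C
Reagents that add atoms: triethylsilyl trifluoromethanesulfonate, CC[Si](CC)(CC)OS(=O)(=O)C(F)(F)F
Why: Silyl triflate silylation of the tertiary alcohol; it prevents alkoxide–carbene reactions in step 13 and protects the alcohol from the organometallic reagents later.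

Step 13
Reactants: 18 triethylsilyl enol ether of step 12; 19 bromoform
Product: 21 6-allyl-3-bromo-2-methoxy-2,5a,7-trimethyl-7-(triethylsilyloxy)-2,5,5a,6,7,8,9,9a-octahydrobenzo[b]oxepine (trans-fused; ketal epimers), via dibromocyclopropane 20 (not isolated)
Conditions: CHBr3, KOtBu, pentane, −20 → 0 °C; then AgBF4, 2,6-di-tert-butyl-4-methylpyridine, MeOH, 0 → 23 °C
Reagents that add atoms: methanol, CO
Why: Dibromocarbene, formed from bromoform by α-elimination, is electrophilic and adds stereospecifically to the electron-rich C14=C17 enol ether in preference to the monosubstituted allyl alkene, giving the dibromo-oxabicyclo[4.1.0]heptane 20 (either face leads on). Silver ion removes the endo bromide while the C14–C17 bond opens in a disrotatory electrocyclic fashion, so the six-membered ether grows into the seven-membered ring by ring enlargement (not by an end-to-end cyclisation) and the carbene carbon becomes C15 with the new C14–C15 and C15–C17 bonds. The cation is both a 2-bromoallyl cation and a tertiary oxocarbenium ion, and methanol captures it at C17, the oxygen-stabilised terminus. The closest known reaction type is dihalocarbene addition to glycals and other cyclic enol ethers followed by silver- or base-promoted expansion to 2-halo-oxepenes trapped by alcohols. The only new stereocentre is the ketal carbon C17; it is not controlled and need not be, because step 14 replaces methoxy by a second methyl. The step needs chemoselectivity (the trisubstituted enol ether is far more nucleophilic than the terminal alkene), regioselective bond cleavage (only the internal cyclopropane bond can open to an oxygen-stabilised cation) and buffering (the hindered pyridine keeps the tertiary silyl ether intact). The C11/C21 trans fusion and the C10 and C24 centres are remote from the reacting bonds and untouched.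

Step 14
Reactants: 21 bromo ketal of step 13
Product: 22 6-allyl-3-bromo-2,2,5a,7-tetramethyl-7-(triethylsilyloxy)-2,5,5a,6,7,8,9,9a-octahydrobenzo[b]oxepine
Conditions: Me3Al, TMSOTf, CH2Cl2, −78 → −30 °C
Reagents that add atoms: trimethylaluminium, C[Al](C)C
Why: TMSOTf ionises the allylic ketal to the same oxocarbenium ion and Me3Al transfers methyl to its oxygen-bearing terminus C17 (Ferrier-type C-alkylation; known gem-dimethylation of cyclic methyl ketals); both ketal epimers converge and no stereocentre remains at C17.

Step 15
Reactants: 22 alkenyl bromide of step 14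
Product: 25 6-allyl-2,2,5a,7-tetramethyl-7-(triethylsilyloxy)octahydrobenzo[b]oxepin-3(2H)-one, via alkenyllithium 23 (not isolated), via alkenylboronate 24 (not isolated)
Conditions: t-BuLi, Et2O, −78 °C; B(OMe)3, −78 → 0 °C; then NaOH, H2O2, 0 °C
Reagents that add atoms: hydrogen peroxide, OO
Why: Bromine–lithium exchange, borylation and oxidation of the alkenylboronate give the enol, which tautomerises to the C15 ketone; the carbonyl position is dictated by the bromine, that is by the carbene carbon.

Step 16
Reactants: 25 allyl oxepanone of step 15
Product: 27 2-[2,2,5a,7-tetramethyl-3-oxo-7-(triethylsilyloxy)decahydrobenzo[b]oxepin-6-yl]acetic acid, via aldehyde 26 (not isolated)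
Conditions: O3, CH2Cl2, −78 °C; Me2S; then NaClO2, NaH2PO4, 2-methylbut-2-ene, t-BuOH/H2O, 0 °C
Reagents that add atoms: ozone, [O-][O+]=O; sodium chlorite, [Na+].[O-]Cl=O
Why: Ozonolysis cleaves the only alkene and Pinnick oxidation gives the acid without touching ketone or silyl ether; the carboxyl carbon is the one expelled in step 24, leaving C9.

Step 17
Reactants: 28 4,4-dimethylcyclohex-2-en-1-one; 29 isoprene
Product: 30 (4aR,8aS)-4,4,6-trimethyl-3,4,4a,5,8,8a-hexahydronaphthalen-1(2H)-one (cis-fused)
Conditions: (S)-B-(o-tolyl) diphenylprolinol-derived oxazaborolidine·Tf2NH (20 mol%), isoprene (excess), CH2Cl2, −20 → 23 °C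
Reagents that add atoms: none
Why: Lewis-acid-catalysed Diels–Alder reaction; the para rule places the methyl-bearing C2 1,4 to C5, suprafacial addition gives the cis fusion at C5/C6, and the chiral oxazaborolidinium ion selects the enone face.

Step 18
Reactants: 30 octalone of step 17
Product: 32 cis-4,4,6-trimethyl-3,4,4a,8a-tetrahydronaphthalene-1,5(2H,8H)-dione (C7 enone and C32 ketone), via allylic alcohol 31 (not isolated)
Conditions: SeO2 (0.5 equiv), t-BuOOH, CH2Cl2, 23 °C; then Dess–Martin periodinane, NaHCO3, CH2Cl2, 23 °C
Reagents that add atoms: selenium dioxide, O=[Se]=O; tert-butyl hydroperoxide, CC(C)(C)OO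
Why: Selenium dioxide allylic oxidation (ene reaction, then [2,3]-sigmatropic shift) functionalises the more substituted end of the alkene and prefers the ring CH2 (C7) over the methyl; oxidation of the epimeric alcohols gives one enone.

Step 19
Reactants: 32 ene-dione of step 18
Product: 33 cis-2,8,8-trimethyl-5-methylene-4a,5,6,7,8,8a-hexahydronaphthalen-1(4H)-one
Conditions: Zn, CH2Br2, TiCl4, THF/CH2Cl2, 0 → 23 °C
Reagents that add atoms: dibromomethane, BrCBr
Why: Takai–Lombardo methylenation is non-basic, so C5 and C6 are not epimerised, and it selects the saturated, less hindered C32 ketone over the conjugated C7 carbonyl flanked by C2 and C6.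

Step 20
Reactants: 33 methylene enone of step 19
Product: 34 spiro-epoxide of 33 at C32 (epoxide oxygen cis to H-5)
Conditions: mCPBA, NaHCO3, CH2Cl2, 0 °C
Reagents that add atoms: 3-chloroperoxybenzoic acid, OOC(=O)c1cccc(Cl)c1
Why: Prilezhaev epoxidation of the only electron-rich alkene; the peracid approaches from the convex face, away from the axial C7 branch of ring C. That is the face a methyl nucleophile would also have chosen, which is why the carbinol is built by oxygen delivery.

Step 21
Reactants: 34 epoxy enone of step 20
Product: 36 5-hydroxy-2,5,8,8-tetramethyloctahydronaphthalen-1(2H)-one (cis-fused; H-2 and H-4a and H-8a all cis; 5-OH cis to H-4a), via enolate 35 (not isolated)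
Conditions: L-Selectride (LiB(s-Bu)3H), THF, −78 °C; then LiEt3BH, −78 → 0 °C; aq. NH4Cl
Reagents that add atoms: none
Why: Conjugate reduction of the β-unsubstituted enone stores the C7 ketone as its enolate while LiEt3BH opens the epoxide at CH2, giving the C32 carbinol with methyl on the concave face. Axial protonation at C2 on work-up places the methyl equatorial (the stable epimer of the cis series), and the mild quench avoids epimerisation at C6.

Step 22
Reactants: 36 hydroxy decalone of step 21
Product: 37 triethylsilyl ether of 36
Conditions: TESOTf, 2,6-lutidine, CH2Cl2, −78 °C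
Reagents that add atoms: triethylsilyl trifluoromethanesulfonate, CC[Si](CC)(CC)OS(=O)(=O)C(F)(F)F
Why: Silylation of the tertiary alcohol at low temperature is much faster than enol silylation of the hindered ketone; the ether protects the alcohol from the ylide and organolithium steps.

Step 23
Reactants: 37 silyloxy decalone of step 22
Product: 38 (E)-1-(bromomethylene)-2,5,8,8-tetramethyl-5-(triethylsilyloxy)decahydronaphthalene (Br cis to C2 and trans to C6)
Conditions: Ph3PCH2Br·Br, NaHMDS, THF, −60 → 23 °C
Reagents that add atoms: (bromomethyl)triphenylphosphonium bromide, BrC[P+](c1ccccc1)(c1ccccc1)c1ccccc1.[Br-]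
Why: Wittig bromomethylenation, known on hindered ring-fusion cyclohexanones to place bromine away from the more encumbered α-carbon; here C6, which bears the quaternary C27, outweighs the methyl-bearing C2, so the E isomer should form.

Step 24
Reactants: 27 acid of step 16; 38 alkenyl bromide of step 23
Product: 42 bis(triethylsilyl) ether of 43, via tetrachlorophthalimidyl ester 39 (not isolated), via alkenyllithium 40 (not isolated), via alkenylzinc chloride 41 (not isolated)
Conditions: 27, N-hydroxytetrachlorophthalimide, DIC, CH2Cl2, 23 °C; 38, t-BuLi, Et2O, −78 °C, then ZnCl2; Ni(acac)2 (10 mol%), 2,2'-bipyridine, THF/DMF, 23 °C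
Reagents that add atoms: none
Why: Nickel-catalysed decarboxylative alkenylation of a redox-active ester; electron transfer and loss of CO2 give the primary C9 radical, which is captured by the alkenylnickel species formed from the configurationally stable alkenylzinc. The C8–C9 bond forms with retention of the E geometry, and the ketone and silyl ethers are tolerated.

Step 25
Reactants: 42 bis(triethylsilyl) ether of step 24
Product: 43 CNP0232921.1
Conditions: HF·pyridine, pyridine, THF, 0 → 23 °C
Reagents that add atoms: none
Why: Fluoride-mediated cleavage of both tertiary silyl ethers; the pyridine buffer spares the tertiary alcohols, the α-alkoxy ketone and the exocyclic alkene.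

## Compound list

1 | 2-methylcyclohex-2-en-1-one | CC1=CCCCC1=O | starting material
2 | (S)-2-methylcyclohex-2-en-1-ol | CC1=CCCC[C@@H]1O | intermediate
3 | (S)-tert-butyldimethyl[(2-methylcyclohex-2-en-1-yl)oxy]silane | CC1=CCCC[C@@H]1O[Si](C)(C)C(C)(C)C | intermediate
4 | (S)-4-(tert-butyldimethylsilyloxy)-3-methylcyclohex-2-en-1-one | O=C1C=C(C)[C@@H](O[Si](C)(C)C(C)(C)C)CC1 | intermediate
5 | 2-(2-bromoethyl)-2-methyl-1,3-dioxolane | CC1(CCBr)OCCO1 | starting material
6 | [2-(2-methyl-1,3-dioxolan-2-yl)ethyl]magnesium bromide | CC1(CC[Mg]Br)OCCO1 | intermediate (not isolated)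
7 | (3S,4S)-4-(tert-butyldimethylsilyloxy)-3-methyl-3-[2-(2-methyl-1,3-dioxolan-2-yl)ethyl]-1-(trimethylsilyloxy)cyclohex-1-ene (side chain trans to OTBS) | C[Si](C)(C)OC1=C[C@](C)(CCC2(C)OCCO2)[C@@H](O[Si](C)(C)C(C)(C)C)CC1 | intermediate
8 | 2-[(dimethylamino)methyl] ketone from 7 (Mannich base, C10 epimers) | CN(C)CC1[C@](C)(CCC2(C)OCCO2)[C@@H](O[Si](C)(C)C(C)(C)C)CCC1=O | intermediate (not isolated)
9 | trimethylammonium iodide of 8 | C[N+](C)(C)CC1[C@](C)(CCC2(C)OCCO2)[C@@H](O[Si](C)(C)C(C)(C)C)CCC1=O.[I-] | intermediate (not isolated)
10 | (3S,4S)-4-(tert-butyldimethylsilyloxy)-3-methyl-2-methylene-3-[2-(2-methyl-1,3-dioxolan-2-yl)ethyl]cyclohexan-1-one | C=C1[C@](C)(CCC2(C)OCCO2)[C@@H](O[Si](C)(C)C(C)(C)C)CCC1=O | intermediate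
11 | (2S,3S,4S)-2-allyl-4-(tert-butyldimethylsilyloxy)-3-methyl-3-[2-(2-methyl-1,3-dioxolan-2-yl)ethyl]cyclohexan-1-one (allyl cis to 3-methyl) | C=CC[C@H]1[C@](C)(CCC2(C)OCCO2)[C@@H](O[Si](C)(C)C(C)(C)C)CCC1=O | intermediate
12 | 5-allyl-2-hydroxy-2,4a-dimethyloctahydro-6H-chromen-6-one (trans-fused lactol, anomers) | C=CC[C@H]1[C@]2(C)CCC(C)(O)O[C@H]2CCC1=O | intermediate (not isolated)
13 | 5-allyl-2-methoxy-2,4a-dimethyloctahydro-6H-chromen-6-one (trans-fused; allyl cis to 4a-methyl; anomers) | C=CC[C@H]1[C@]2(C)CCC(C)(OC)O[C@H]2CCC1=O | intermediate
14 | 5-allyl-2-methoxy-2,4a-dimethyl-6-methyleneoctahydro-2H-chromene | C=CC[C@H]1[C@]2(C)CCC(C)(OC)O[C@H]2CCC1=C | intermediate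
15 | C24 spiro-epoxide of 14 (oxygen equatorial, trans to the 4a-methyl) | C=CC[C@H]1[C@]2(C)CCC(C)(OC)O[C@H]2CC[C@@]13CO3 | intermediate
16 | 5-allyl-2-methoxy-2,4a,6-trimethyloctahydro-2H-chromen-6-ol (6-OH equatorial, 6-methyl axial) | C=CC[C@H]1[C@]2(C)CCC(C)(OC)O[C@H]2CC[C@]1(C)O | intermediate
17 | 5-allyl-2,4a,6-trimethyl-4a,5,6,7,8,8a-hexahydro-4H-chromen-6-ol (trans-fused enol ether) | C=CC[C@H]1[C@]2(C)CC=C(C)O[C@H]2CC[C@]1(C)O | intermediate
18 | triethylsilyl ether of 17 (precursor of the key step) | C=CC[C@H]1[C@]2(C)CC=C(C)O[C@H]2CC[C@]1(C)O[Si](CC)(CC)CC | intermediate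
19 | bromoform | BrC(Br)Br | starting material
20 | gem-dibromocyclopropane adduct of 18 across C14–C17 (face isomers) | C=CC[C@H]1[C@]2(C)CC3C(Br)(Br)C3(C)O[C@H]2CC[C@]1(C)O[Si](CC)(CC)CC | intermediate (not isolated)
21 | 6-allyl-3-bromo-2-methoxy-2,5a,7-trimethyl-7-(triethylsilyloxy)-2,5,5a,6,7,8,9,9a-octahydrobenzo[b]oxepine (ketal epimers; product of the key step) | C=CC[C@H]1[C@]2(C)CC=C(Br)C(C)(OC)O[C@H]2CC[C@]1(C)O[Si](CC)(CC)CC | intermediate
22 | 6-allyl-3-bromo-2,2,5a,7-tetramethyl-7-(triethylsilyloxy)-2,5,5a,6,7,8,9,9a-octahydrobenzo[b]oxepine | C=CC[C@H]1[C@]2(C)CC=C(Br)C(C)(C)O[C@H]2CC[C@]1(C)O[Si](CC)(CC)CC | intermediate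
23 | C15 alkenyllithium from 22 | C=CC[C@H]1[C@]2(C)CC=C([Li])C(C)(C)O[C@H]2CC[C@]1(C)O[Si](CC)(CC)CC | intermediate (not isolated)
24 | dimethyl C15 alkenylboronate from 23 | C=CC[C@H]1[C@]2(C)CC=C(B(OC)OC)C(C)(C)O[C@H]2CC[C@]1(C)O[Si](CC)(CC)CC | intermediate (not isolated)
25 | 6-allyl-2,2,5a,7-tetramethyl-7-(triethylsilyloxy)octahydrobenzo[b]oxepin-3(2H)-one | C=CC[C@H]1[C@]2(C)CCC(=O)C(C)(C)O[C@H]2CC[C@]1(C)O[Si](CC)(CC)CC | intermediate
26 | C8 aldehyde from 25 | O=CC[C@H]1[C@]2(C)CCC(=O)C(C)(C)O[C@H]2CC[C@]1(C)O[Si](CC)(CC)CC | intermediate (not isolated)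
27 | 2-[2,2,5a,7-tetramethyl-3-oxo-7-(triethylsilyloxy)decahydrobenzo[b]oxepin-6-yl]acetic acid | OC(=O)C[C@H]1[C@]2(C)CCC(=O)C(C)(C)O[C@H]2CC[C@]1(C)O[Si](CC)(CC)CC | intermediate
28 | 4,4-dimethylcyclohex-2-en-1-one | CC1(C)CCC(=O)C=C1 | starting material
29 | isoprene | C=CC(C)=C | starting material
30 | (4aR,8aS)-4,4,6-trimethyl-3,4,4a,5,8,8a-hexahydronaphthalen-1(2H)-one (cis-fused) | CC1=CC[C@H]2[C@@H](C1)C(C)(C)CCC2=O | intermediate
31 | C7 allylic alcohol of 30 (C7 epimers) | CC1=CC[C@H]2[C@@H](C1O)C(C)(C)CCC2=O | intermediate (not isolated)
32 | cis-4,4,6-trimethyl-3,4,4a,8a-tetrahydronaphthalene-1,5(2H,8H)-dione | CC1=CC[C@H]2[C@@H](C1=O)C(C)(C)CCC2=O | intermediate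
33 | cis-2,8,8-trimethyl-5-methylene-4a,5,6,7,8,8a-hexahydronaphthalen-1(4H)-one | CC1=CC[C@H]2[C@@H](C1=O)C(C)(C)CCC2=C | intermediate
34 | C32 spiro-epoxide of 33 (oxygen cis to H-5) | CC1=CC[C@H]2[C@@H](C1=O)C(C)(C)CC[C@@]23CO3 | intermediate
35 | lithium C7 enolate of the reduced epoxy ketone | [Li]OC1=C(C)CC[C@H]2[C@@H]1C(C)(C)CC[C@@]23CO3 | intermediate (not isolated)
36 | 5-hydroxy-2,5,8,8-tetramethyloctahydronaphthalen-1(2H)-one (cis-fused; H-2, H-4a, H-8a cis; 5-OH cis to H-4a) | C[C@@H]1CC[C@H]2[C@@H](C1=O)C(C)(C)CC[C@]2(C)O | intermediate
37 | triethylsilyl ether of 36 | C[C@@H]1CC[C@H]2[C@@H](C1=O)C(C)(C)CC[C@]2(C)O[Si](CC)(CC)CC | intermediate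
38 | (E)-1-(bromomethylene)-2,5,8,8-tetramethyl-5-(triethylsilyloxy)decahydronaphthalene | C[C@@H]1CC[C@H]2[C@@H](/C1=C/Br)C(C)(C)CC[C@]2(C)O[Si](CC)(CC)CC | intermediate
39 | N-(acyloxy)tetrachlorophthalimide of 27 | O=C(C[C@H]1[C@]2(C)CCC(=O)C(C)(C)O[C@H]2CC[C@]1(C)O[Si](CC)(CC)CC)ON1C(=O)c2c(Cl)c(Cl)c(Cl)c(Cl)c2C1=O | intermediate (not isolated)
40 | (E)-alkenyllithium from 38 | C[C@@H]1CC[C@H]2[C@@H](/C1=C/[Li])C(C)(C)CC[C@]2(C)O[Si](CC)(CC)CC | intermediate (not isolated)
41 | (E)-alkenylzinc chloride from 40 | C[C@@H]1CC[C@H]2[C@@H](/C1=C/[Zn]Cl)C(C)(C)CC[C@]2(C)O[Si](CC)(CC)CC | intermediate (not isolated)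
42 | O26,O34-bis(triethylsilyl) ether of 43 | C[C@@H]1CC[C@H]2[C@@H](/C1=C/C[C@H]1[C@]3(C)CCC(=O)C(C)(C)O[C@H]3CC[C@]1(C)O[Si](CC)(CC)CC)C(C)(C)CC[C@]2(C)O[Si](CC)(CC)CC | intermediate
43 | CNP0232921.1 | C[C@@H]1CC[C@H]2[C@@H](/C1=C/C[C@H]1[C@]3(C)CCC(=O)C(C)(C)O[C@H]3CC[C@]1(C)O)C(C)(C)CC[C@]2(C)O | target

## Step count and least certain steps

Total: 25 steps. Longest linear sequence: 18 steps (steps 1–16, then 24 and 25). The eastern branch is 7 steps (17–23).

**Step 13 (key step).** The 1-alkoxy-1-methyl dibromocyclopropane 20 may ionise already under the basic carbene conditions and lose a proton to give bromodienes. The carbene may be consumed by tert-butoxide before it adds. Capture at C14 instead of C17 would give an enol ether. Fallback, from 18, rejoining at 25: epoxidation of the enol ether with dimethyldioxirane in methanol should give the hydroxy methyl ketal F1; Me3Al/TMSOTf should give the 2,2-dimethylpyran-3-ol F2; Dess–Martin oxidation gives the pyranone F3; Me3Al-promoted ring expansion with trimethylsilyldiazomethane, with migration of the unhindered C13 methylene and not the oxygenated quaternary C17, should give the α-silyl oxepanone F4, which is protodesilylated (K2CO3, MeOH) to 25. Here the inserted carbon becomes C14, not C15.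

**Step 17.** The γ,γ-disubstituted enone is a sluggish dienophile, so conversion under the chiral acid may be low, enantioselection may be poor, and prolonged Lewis-acid contact may epimerise C5 to the trans-octalone.

**Step 18.** Selenium dioxide may oxidise the C2 methyl in competition with the neopentyl-like ring methylene C7, or over-oxidise. Fallback, from 30, rejoining at 31: nitrosyl chloride addition and dehydrochlorination (the limonene-to-carvone sequence) should give the unsaturated oxime F5 and, after hydrolysis, the transposed enone F6 (C3 carbonyl, C2=C7 alkene) with unambiguous regiochemistry. Alkaline hydrogen peroxide gives the epoxy ketone F7, and Wharton transposition (N2H4·H2O, AcOH) moves the oxygen to C7, giving 31.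

**Step 23.** Ylide addition to the doubly α-branched ketone may be slow, so enolisation can compete and epimerise C6 (to the trans-decalin) or C2, and the E preference may be incomplete. Fallback, from 37, rejoining at 38: boron–Wittig reaction with lithiated bis(pinacolato)borylmethane (from CH2(Bpin)2 and LiTMP), a smaller and less basic nucleophile, should give the (E)-alkenyl pinacol boronate F8; bromodeboronation with CuBr2 in aqueous methanol returns 38.

**Step 24.** The alkenylzinc may be protonated or homocoupled, the C9 radical may be reduced before capture, the eastern fragment is needed in excess, and some geometry may be lost at nickel. Fallback, from 27, rejoining at 42: photochemical iododecarboxylation (PhI(OAc)2, I2, hν) to the primary iodide F9, zinc insertion (Zn, LiCl, THF) to the alkylzinc iodide F10, and Negishi coupling with 38 (Pd(dppf)Cl2) to 42.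

## Further compounds

F1 | step 13 | 5-allyl-3-hydroxy-2-methoxy-2,4a,6-trimethyl-6-(triethylsilyloxy)octahydro-2H-chromene (epimers at C14 and C17) | C=CC[C@H]1[C@]2(C)CC(O)C(C)(OC)O[C@H]2CC[C@]1(C)O[Si](CC)(CC)CC
F2 | step 13 | 5-allyl-2,2,4a,6-tetramethyl-6-(triethylsilyloxy)octahydro-2H-chromen-3-ol | C=CC[C@H]1[C@]2(C)CC(O)C(C)(C)O[C@H]2CC[C@]1(C)O[Si](CC)(CC)CC
F3 | step 13 | 5-allyl-2,2,4a,6-tetramethyl-6-(triethylsilyloxy)hexahydro-2H-chromen-3(4H)-one | C=CC[C@H]1[C@]2(C)CC(=O)C(C)(C)O[C@H]2CC[C@]1(C)O[Si](CC)(CC)CC
F4 | step 13 | 4-(trimethylsilyl) derivative of oxepanone 25 | C=CC[C@H]1[C@]2(C)CC([Si](C)(C)C)C(=O)C(C)(C)O[C@H]2CC[C@]1(C)O[Si](CC)(CC)CC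
F5 | step 18 | oxime of enone F6 | CC1=C[C@@H]2[C@H](CC1=NO)C(=O)CCC2(C)C
F6 | step 18 | cis-fused enedione with C3 carbonyl and C2=C7 alkene (3,8,8-trimethyl-4a,7,8,8a-tetrahydronaphthalene-2,5(1H,6H)-dione) | CC1=C[C@@H]2[C@H](CC1=O)C(=O)CCC2(C)C
F7 | step 18 | C2–C7 epoxide of F6 | CC12OC1[C@@H]1[C@H](CC2=O)C(=O)CCC1(C)C
F8 | step 23 | (E)-alkenyl pinacol boronate corresponding to 38 | C[C@@H]1CC[C@H]2[C@@H](/C1=C/B1OC(C)(C)C(C)(C)O1)C(C)(C)CC[C@]2(C)O[Si](CC)(CC)CC
F9 | step 24 | 6-(iodomethyl)-2,2,5a,7-tetramethyl-7-(triethylsilyloxy)octahydrobenzo[b]oxepin-3(2H)-one | IC[C@H]1[C@]2(C)CCC(=O)C(C)(C)O[C@H]2CC[C@]1(C)O[Si](CC)(CC)CC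
F10 | step 24 | alkylzinc iodide from F9 | I[Zn]C[C@H]1[C@]2(C)CCC(=O)C(C)(C)O[C@H]2CC[C@]1(C)O[Si](CC)(CC)CC
A1 | alternative 1 | (E)-6,6,9-trimethyldeca-1,7,9-trien-3-one | C=CC(=O)CCC(C)(C)/C=C/C(C)=C
A2 | alternative 1 | cis-fused octalone with C32 ketone and C2=C7 alkene | CC1=C[C@H]2C(C)(C)CCC(=O)[C@H]2CC1
A3 | alternative 2 | 1,6-enyne Weinreb amide carrying the western bicycle | C[C@H](CC[C@H](C(=O)N(C)OC)C=C(C)C)C#CC[C@H]1[C@]2(C)CC[C@H](O[Si](C)(C)C(C)(C)C)C(C)(C)O[C@H]2CC[C@]1(C)O
A4 | alternative 2 | ring C alkylidene cyclohexane with C6 isopropenyl and C5 Weinreb amide | C[C@@H]1CC[C@H](C(=O)N(C)OC)[C@H](C(C)=C)/C1=C/C[C@H]1[C@]3(C)CC[C@H](O[Si](C)(C)C(C)(C)C)C(C)(C)O[C@H]3CC[C@]1(C)O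
A5 | alternative 3 | 4-methylpent-3-enylmagnesium bromide | CC(C)=CCC[Mg]Br
A6 | alternative 3 | 2-allyl-3-methyl-3-(4-methylpent-3-enyl)-4-silyloxycyclohexanone | C=CC[C@H]1[C@](C)(CCC=C(C)C)[C@@H](O[Si](C)(C)C(C)(C)C)CCC1=O
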